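## The problem

Target 39 is a (2S)-5,7-dihydroxyflavanone whose C6 is bonded to C3 of a cyclohexene. The cyclohexene carries a 4-methylpent-3-enyl chain on C1 (C1=C2), a 4-hydroxy-3-prenylbenzoyl group on C4 and a 2,4-dihydroxyphenyl group on C5; C3, C4 and C5 are contiguous stereocentres, all-trans (3R,4R,5S).

The flavanone C2 centre is too far from the triad to be controlled by it, so each half must be made enantiopure by reagent control and the two joined late. Within the triad, C4 is alpha to the aryl ketone and will settle into the all-equatorial arrangement. C3 and C5 cannot be equilibrated, so their cis-1,3 relation has to be set kinetically.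

A 5,7-dioxygenated flavanone does not distinguish C6 from C8 towards electrophiles, and ring closure of an acylphloroglucinol has the same ambiguity, so the point of attachment must be fixed by construction.

Sensitive groups: three trisubstituted alkenes (acid closes a prenyl group onto its ortho phenol, and hydrogenation is excluded); the flavanone, which opens by retro-oxa-Michael reaction under base and can epimerise at C2; and five phenols.

The enabling feature is ring A. C6 sits between the C5 and C7 oxygens, C8 is unsubstituted, and C8a–O1 and C4a–C4 are the enol-ether carbon and the alpha carbon of a dihydropyranone. The six ring A carbons are therefore what a siloxyalkyne (C6, C7) and a dihydropyranone-derived vinylketene (C5, C8, C8a, C4a) deliver in a benzannulation.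

## Retrosynthesis

**Protecting groups and oxidation level (39 back to 35).** No skeletal bond is cut. The phenols are carried as methoxymethyl ethers (38), the C7 oxygen as the triisopropylsilyl ether that the alkyne brings (37), and the C4 aroyl group as a triethylsilyl-protected carbinol (36, 35). The ketone is masked because an enolisable aryl ketone would not survive the amide bases and organometallics needed to make the siloxyalkyne, and it would absorb the light used in the Wolff step. The carbinol is an inert spectator, and oxidation after ring A is built returns C4 alpha to a ketone, where the all-trans arrangement is the stable one.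

**Ring A (35 to 24 + 31).** The flavanone C5–C6, C7–C8 and C4a–C5 bonds are cut, giving siloxyalkyne 24 and diazo ketone 31. The neighbouring cuts were rejected: joining an intact flavanone to a cyclohexenyl electrophile at C6–C3, or closing the pyranone on an acylphloroglucinol, both leave the 6/8 question open and put the C3 or C2 centre at risk. Here C3 is already bonded to the alkyne carbon that becomes C6, and C2 is already in the pyranone. Each precursor is about half the target, and all four stereocentres are in place before the coupling. The forward step needs a regioselective ketene–alkyne [2+2] and must tolerate the alkenes and acetals.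

**Diazo ketone (31 to 29, 28, then 2 + 26).** The C–CHN2 bond is cut back to acid 29 and ester 28. The dihydropyranone is cut at O1–C2 and C3–C4 into aldehyde 2 and the bis(silyl) dienol ether 26 of ethyl 2,4-dioxopentanoate 25. This places the carboxyl carbon on C6 directly, which a later functionalisation of a 6-unsubstituted dihydropyranone could not do cleanly. The forward reaction must set the single stereocentre by catalyst control and must avoid base, which opens the ring.

**Ynol ether (24 to 21 and 20).** The C≡C–O unit is taken back through ynolate 23 and acetylide 22 to dibromoalkene 21 and aldehyde 20, so the alkyne carbon and its oxygen are added after all carbon–carbon work on the ring is done. Non-basic reagents are needed because 20 is a beta,gamma-unsaturated aldehyde with a stereocentre at its alpha carbon.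

**C3 (20 and 19 to 17 and 16).** The C3–CH2 bond is cut by a [2,3]-Wittig transform to the stannylmethyl ether 17 of tertiary allylic alcohol 16. Two more direct cuts were rejected on stereochemical grounds. Conjugate alkynylation of enone 15 would follow the C5 aryl group and give the 3,5-trans isomer. A Diels–Alder reaction of an alkynyl diene with a cinnamoyl dienophile would, by the endo rule, put C3 cis to the C4 carbonyl and hence trans to C5. The sigmatropic shift is suprafacial, so the C1 oxygen configuration is transferred to C3 with certainty, and the ring alkene ends up at C1=C2.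

**Side chain (16 to 15).** The C1–CH2 bond is cut to enone 15 and a 4-methylpent-3-enyl organometallic. The forward addition must be 1,2-selective and must come from the face that leaves the hydroxyl cis to the C5 aryl group.

**Aroyl carbon (15 and 14 to 8 + 11).** The carbinol–aryl bond is cut to aldehyde 8 and aryl bromide 11 (from 4-bromophenol 9 via 10). Adding the aryl group as a nucleophile gives the masked ketone directly, and the enone is released from the amino silyl enol ether in the same operation.

**Cyclohexenone (8 to 3 + 7).** The C3–C4 and C5–C6 bonds are cut by a Diels–Alder transform to enal 3 (from 2, from 1) and the chiral 1-amino-3-siloxy diene 7 (from 4 and 5 via 6). The (E)-enal fixes C4/C5 trans and the auxiliary fixes the absolute configuration, so the two non-epimerisable relationships are each set by a dependable element.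

## Roads not taken

**Alternative 1:** The C3–C4 ring bond is cut. In the forward direction the silyl ketene acetal of lactone A1 undergoes an Ireland–Claisen ring contraction to the all-cis acid A2, which would then be epimerised at C4.
- Merits: the cis relation of C3 and C5 comes from the boat transition state enforced by the lactone, ring A is a cheap phloroglucinol unit present from the start, and no photochemistry is needed. In these respects it is as good as or better than the chosen route.
- Weak points: A1 needs a quaternary carbinol centre set relative to C5. The acid of A2 must become an aryl ketone at a crowded carbon. The flavanone must then be built on a tris-protected phloroglucinol, where closure onto either ortho oxygen gives the 6- or the 8-substituted isomer, and C2 is set late on a substrate that already carries three stereocentres.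
- Against the alternative's simpler ring A, the chosen plan offers unambiguous 6-substitution and a C2 centre made before the coupling.

**Alternative 2:** The C5–C6 and C1=C2 bonds are cut. Silyl enol ether A3 adds to arylidene keto phosphonate A4 under copper ditriflate with a chiral bis(oxazoline), and the phosphonate carbanion then closes onto the ketone to give cyclohexenone A5.
- Merits: it is catalytic and asymmetric, the side chain and the C1=C2 position come from sulcatone, and C4/C5 trans is the stable arrangement. It reaches a cyclohexene core in far fewer steps than the fifteen steps to 24.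
- Weak points: C3 emerges as a ketone. Turning it into a C–H stereocentre bearing ring A means adding a carbon nucleophile next to an acidic beta-keto ester and then removing the oxygen with facial control, in which the adjacent C4 group and the C5 aryl group pull in opposite directions. The ester must still become the aryl ketone, and the flavanone question of alternative 1 returns.
- Against the alternative's shorter ring synthesis, the chosen plan sets C3 by a suprafacial rearrangement and never has a carbonyl at C3.

**Alternative 3:** The C4–C5 bond is cut. Acid converts the ortho-hydroxybenzylic alcohol of A6 into an ortho-quinone methide, which the enol of the aryl ketone attacks to give A7.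
- Merits: both aryl groups and the ketone are in place, and the closure goes through a chair with C4 free to equilibrate, so all-trans should result without an auxiliary. On the triad alone this is the most direct of the four roads.
- Weak points: the acid acts on a substrate with prenyl groups and acetals. The quinone methide can be intercepted by the C1=C2 alkene in a hetero-Diels–Alder reaction. A6 needs a geometrically defined trisubstituted alkene and an open-chain C3 centre. One phenol must be left free among protected ones, and the flavanone remains to be built.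
- Against the alternative's direct closure, the chosen plan offers a neutral key step that closes ring A without touching the triad and without the flavanone regiochemistry problem.

Key step: step 20

Abbreviations: Ar1 = 2,4-bis(methoxymethoxy)phenyl; Ar2 = 4-(methoxymethoxy)-3-(3-methylbut-2-en-1-yl)phenyl. Cyclohexene locants are those of the names given (C1 bears the 4-methylpent-3-enyl chain or its precursor oxygen).

Assumption 1: the facial sense of the (S)-BINOL titanium catalyst is taken by analogy with simple aromatic aldehydes; if it is reversed, the antipodal ligand is used. Diene 7 is made from the enantiomer of auxiliary 5 that delivers the drawn configuration of 8.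

Assumption 2: the carbinol carbon made in step 8 is carried as a mixture of epimers, since step 22 turns it into the ketone carbon.

## Route

Step 1
Reactants: 1 2,4-dihydroxybenzaldehyde
Product: 2 2,4-bis(methoxymethoxy)benzaldehyde
Conditions: MOMCl, iPr2NEt, CH2Cl2, 0 °C to reflux
Reagents that add atoms: chloromethyl methyl ether, COCCl
Why: O-alkylation of both phenols with the chloromethyl ether (acetal protection); the chelated 2-hydroxyl needs excess reagent and warming.

Step 2
Reactants: 2 2,4-bis(methoxymethoxy)benzaldehyde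
Product: 3 (E)-3-[2,4-bis(methoxymethoxy)phenyl]prop-2-enal
Conditions: Ph3P=CHCHO, toluene, 80 °C
Reagents that add atoms: (triphenylphosphoranylidene)acetaldehyde, O=CC=P(c1ccccc1)(c1ccccc1)c1ccccc1
Why: Wittig olefination with a formyl-stabilised ylide should give the (E)-enal; the aryl aldehyde reacts faster than the conjugated product.

Step 3
Reactants: 4 (E)-4-methoxybut-3-en-2-one; 5 trans-2,5-diphenylpyrrolidine
Product: 6 (E)-4-(trans-2,5-diphenylpyrrolidin-1-yl)but-3-en-2-one
Conditions: CH2Cl2, rt
Reagents that add atoms: none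
Why: Addition–elimination of the amine on the vinylogous ester gives the (E)-vinylogous amide.

Step 4
Reactants: 6 (E)-4-(trans-2,5-diphenylpyrrolidin-1-yl)but-3-en-2-one
Product: 7 trans-1-[(1E)-3-(tert-butyldimethylsilyloxy)buta-1,3-dien-1-yl]-2,5-diphenylpyrrolidine
Conditions: KN(SiMe3)2, THF, −78 °C; TBSCl
Reagents that add atoms: tert-butyldimethylsilyl chloride, CC(C)(C)[Si](C)(C)Cl
Why: Kinetic deprotonation of the methyl ketone and O-silylation give the 1-amino-3-siloxy diene.

Step 5
Reactants: 3 (E)-3-[2,4-bis(methoxymethoxy)phenyl]prop-2-enal; 7 trans-1-[(1E)-3-(tert-butyldimethylsilyloxy)buta-1,3-dien-1-yl]-2,5-diphenylpyrrolidine of the appropriate hand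
Product: 8 (1R,2S,6S)-6-Ar1-4-(tert-butyldimethylsilyloxy)-2-(trans-2,5-diphenylpyrrolidin-1-yl)cyclohex-3-ene-1-carbaldehyde
Conditions: toluene, 25 to 45 °C
Reagents that add atoms: none
Why: Diels–Alder reaction of an electron-rich amino siloxy diene with an enal, a known use of chiral dienes of this class; the amino terminus bonds to the enal alpha carbon, the (E)-enal gives the formyl and aryl groups trans, and the C2-symmetric pyrrolidine shields one diene face and so sets both retained centres.

Step 6
Reactants: 9 4-bromophenol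
Product: 10 4-bromo-2-(3-methylbut-2-en-1-yl)phenol
Conditions: NaH, toluene, 0 °C; prenyl bromide, rt
Reagents that add atoms: 1-bromo-3-methylbut-2-ene, CC(C)=CCBr
Why: C-alkylation of the sodium phenoxide in a non-polar solvent goes ortho because the para position is blocked.

Step 7
Reactants: 10 4-bromo-2-(3-methylbut-2-en-1-yl)phenol
Product: 11 4-bromo-1-(methoxymethoxy)-2-(3-methylbut-2-en-1-yl)benzene
Conditions: MOMCl, iPr2NEt, CH2Cl2, 0 °C to rt
Reagents that add atoms: chloromethyl methyl ether, COCCl
Why: Acetal protection of the phenol, as in step 1.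

Step 8
Reactants: 11 4-bromo-1-(methoxymethoxy)-2-(3-methylbut-2-en-1-yl)benzene; 8 (1R,2S,6S)-6-Ar1-4-(tert-butyldimethylsilyloxy)-2-(trans-2,5-diphenylpyrrolidin-1-yl)cyclohex-3-ene-1-carbaldehyde
Product: 14 (4S,5S)-5-Ar1-4-[Ar2(hydroxy)methyl]cyclohex-2-en-1-one, via aryllithium 12 (not isolated), via amino silyl enol ether carbinol 13 (not isolated)
Conditions: 11, n-BuLi, THF, −78 °C; then 8, −78 °C; aq NH4Cl; then HF·pyridine, MeCN, 0 °C
Reagents that add atoms: none
Why: Bromine–lithium exchange and 1,2-addition of the aryllithium to the aldehyde give the carbinol (either epimer serves); fluoride cleavage of the silyl enol ether and beta-elimination of the amine then release the enone without touching C4 or C5.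

Step 9
Reactants: 14 (4S,5S)-5-Ar1-4-[Ar2(hydroxy)methyl]cyclohex-2-en-1-one
Product: 15 (4S,5S)-5-Ar1-4-[Ar2(triethylsilyloxy)methyl]cyclohex-2-en-1-one
Conditions: TESOTf, 2,6-lutidine, CH2Cl2, −78 °C
Reagents that add atoms: triethylsilyl trifluoromethanesulfonate, CC[Si](CC)(CC)OS(=O)(=O)C(F)(F)F
Why: Silylation of a hindered secondary alcohol with a silyl triflate; the triethylsilyl ether withstands the bases that follow and can later be removed beside an aryl triisopropylsilyl ether.

Step 10
Reactants: 15 (4S,5S)-5-Ar1-4-[Ar2(triethylsilyloxy)methyl]cyclohex-2-en-1-one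
Product: 16 (1R,4S,5S)-5-Ar1-1-(4-methylpent-3-en-1-yl)-4-[Ar2(triethylsilyloxy)methyl]cyclohex-2-en-1-ol
Conditions: (4-methylpent-3-enyl)magnesium bromide, CeCl3, THF, −78 °C
Reagents that add atoms: (4-methylpent-3-en-1-yl)magnesium bromide, CC(C)=CCC[Mg]Br
Why: Organocerium 1,2-addition avoids enolisation and conjugate addition; axial attack on the half-chair with both substituents equatorial, as with 5-substituted cyclohexenones, should place the hydroxyl cis to the C5 aryl group (1R), and the minor epimer is removed by chromatography.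

Step 11
Reactants: 16 (1R,4S,5S)-5-Ar1-1-(4-methylpent-3-en-1-yl)-4-[Ar2(triethylsilyloxy)methyl]cyclohex-2-en-1-ol
Product: 17 tributylstannylmethyl ether of 16
Conditions: KH, 18-crown-6, Bu3SnCH2I, THF, 0 °C to rt
Reagents that add atoms: (iodomethyl)tributylstannane, CCCC[Sn](CCCC)(CCCC)CI
Why: Williamson etherification of the tertiary potassium alkoxide with a reactive primary iodide.

Step 12
Reactants: 17 tributylstannylmethyl ether of 16
Product: 19 (3R,4R,5S)-5-Ar1-3-(hydroxymethyl)-1-(4-methylpent-3-en-1-yl)-4-[Ar2(triethylsilyloxy)methyl]cyclohex-1-ene, via lithiomethyl ether 18 (not isolated)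
Conditions: n-BuLi, THF, −78 °C
Reagents that add atoms: none
Why: Tin–lithium exchange gives the alpha-alkoxy organolithium, which undergoes [2,3]-Wittig rearrangement; the shift is suprafacial, so the new C3–C bond forms on the face that carried the oxygen (cis to the C5 aryl, trans to the C4 group) and the alkene moves to C1=C2, which sets C3.

Step 13
Reactants: 19 (3R,4R,5S)-5-Ar1-3-(hydroxymethyl)-1-(4-methylpent-3-en-1-yl)-4-[Ar2(triethylsilyloxy)methyl]cyclohex-1-ene
Product: 20 (3R,4R,5S)-5-Ar1-3-formyl-1-(4-methylpent-3-en-1-yl)-4-[Ar2(triethylsilyloxy)methyl]cyclohex-1-ene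
Conditions: DMP, pyridine, CH2Cl2, 0 °C
Reagents that add atoms: none
Why: Buffered periodinane oxidation is non-basic, so the beta,gamma-unsaturated aldehyde should neither epimerise at C3 nor move into conjugation.

Step 14
Reactants: 20 (3R,4R,5S)-5-Ar1-3-formyl-1-(4-methylpent-3-en-1-yl)-4-[Ar2(triethylsilyloxy)methyl]cyclohex-1-ene
Product: 21 (3R,4S,5S)-5-Ar1-3-(2,2-dibromoethenyl)-1-(4-methylpent-3-en-1-yl)-4-[Ar2(triethylsilyloxy)methyl]cyclohex-1-ene
Conditions: CBr4, PPh3, Et3N, CH2Cl2, 0 °C
Reagents that add atoms: carbon tetrabromide, BrC(Br)(Br)Br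
Why: Corey–Fuchs dibromo-olefination with the non-basic ylide Ph3P=CBr2 adds the second alkyne carbon without risk to C3.

Step 15
Reactants: 21 (3R,4S,5S)-5-Ar1-3-(2,2-dibromoethenyl)-1-(4-methylpent-3-en-1-yl)-4-[Ar2(triethylsilyloxy)methyl]cyclohex-1-ene
Product: 24 (3R,4R,5S)-5-Ar1-1-(4-methylpent-3-en-1-yl)-4-[Ar2(triethylsilyloxy)methyl]-3-[(triisopropylsilyloxy)ethynyl]cyclohex-1-ene, via lithium acetylide 22 (not isolated), via lithium ynolate 23 (not isolated)
Conditions: n-BuLi (2.1 equiv), THF, −78 °C; LiOOtBu (from t-BuOOH, LiN(SiMe3)2), −78 to 0 °C; TIPSOTf, −78 °C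
Reagents that add atoms: tert-butyl hydroperoxide, CC(C)(C)OO; triisopropylsilyl trifluoromethanesulfonate, CC(C)[Si](C(C)C)(C(C)C)OS(=O)(=O)C(F)(F)F
Why: Bromine–lithium exchange and 1,2-hydrogen shift (second stage of the Corey–Fuchs reaction) give the acetylide; electrophilic oxygen transfer from the lithium peroxide gives the ynolate, which the bulky silyl triflate silylates on oxygen.

Step 16
Reactants: 25 ethyl 2,4-dioxopentanoate
Product: 26 ethyl (2Z)-2,4-bis(trimethylsilyloxy)penta-2,4-dienoate
Conditions: TMSOTf (2.3 equiv), Et3N, Et2O, 0 °C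
Reagents that add atoms: trimethylsilyl trifluoromethanesulfonate, C[Si](C)(C)OS(=O)(=O)C(F)(F)F
Why: Soft enolisation and O-silylation, first at the enolised 1,3-dicarbonyl and then at the remaining methyl ketone, give the bis(silyl) dienol ether.

Step 17
Reactants: 2 2,4-bis(methoxymethoxy)benzaldehyde; 26 ethyl (2Z)-2,4-bis(trimethylsilyloxy)penta-2,4-dienoate
Product: 28 ethyl (2S)-2-Ar1-4-oxo-3,4-dihydro-2H-pyran-6-carboxylate, via hydroxy diketo ester 27 (not isolated)
Conditions: Ti(OiPr)4 (10 mol %), (S)-BINOL (10 mol %), 4 Å MS, THF, −78 to −20 °C; then CSA (10 mol %), CH2Cl2, 0 °C to rt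
Reagents that add atoms: none
Why: Hetero-Diels–Alder reaction in its stepwise form: a vinylogous Mukaiyama aldol addition of the terminal CH2 to the aldehyde held by the BINOL titanium complex, which selects the aldehyde face and sets the stereocentre; the hydroxy diketo ester then closes onto the alpha-keto carbon and loses water under mild acid.

Step 18
Reactants: 28 ethyl (2S)-2-Ar1-4-oxo-3,4-dihydro-2H-pyran-6-carboxylate
Product: 29 (2S)-2-Ar1-4-oxo-3,4-dihydro-2H-pyran-6-carboxylic acid
Conditions: Me3SnOH, ClCH2CH2Cl, 70 °C; dilute HCl wash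
Reagents that add atoms: trimethyltin hydroxide, C[Sn](C)(C)O
Why: Neutral tin hydroxide cleaves the activated ester without forming the C3 enolate, which would open the ring by beta-elimination and destroy the C2 centre.

Step 19
Reactants: 29 (2S)-2-Ar1-4-oxo-3,4-dihydro-2H-pyran-6-carboxylic acid
Product: 31 (2S)-2-Ar1-6-(diazoacetyl)-2,3-dihydro-4H-pyran-4-one, via acid chloride 30 (not isolated)
Conditions: 1-chloro-N,N,2-trimethylprop-1-en-1-amine, CH2Cl2, 0 °C; then CH2N2 (excess), Et2O, −20 to 0 °C
Reagents that add atoms: diazomethane, C=[N+]=[N-]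
Why: Acylation of diazomethane by the acid chloride (first stage of the Arndt–Eistert sequence); the chloroenamine makes the chloride without HCl, so the acetals are safe, and low temperature favours acylation over dipolar addition to the ring alkene.

Step 20
Reactants: 24 (3R,4R,5S)-5-Ar1-1-(4-methylpent-3-en-1-yl)-4-[Ar2(triethylsilyloxy)methyl]-3-[(triisopropylsilyloxy)ethynyl]cyclohex-1-ene; 31 (2S)-2-Ar1-6-(diazoacetyl)-2,3-dihydro-4H-pyran-4-one
Product: 35 (2S)-2-Ar1-5-hydroxy-7-(triisopropylsilyloxy)flavanone bonded at C6 to C3 of the (3R,4R,5S)-cyclohexene of 24, via vinylketene 32 (not isolated), via vinylcyclobutenone 33 (not isolated), via dienylketene 34 (not isolated)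
Conditions: hν (365 nm), ClCH2CH2Cl, rt, slow addition of 31 (1.5 equiv) to 24; then 80 °C
Reagents that add atoms: none
Why: Light expels N2 from 31 and the 1,2-shift of the pyranone C6 (Wolff rearrangement) gives vinylketene 32, which the electron-rich siloxyalkyne 24 traps in a [2+2] cycloaddition to give vinylcyclobutenone 33. Warming opens 33 by 4-pi electrocyclic cleavage to dienylketene 34, and 6-pi electrocyclisation followed by enolisation gives the phenol; the closest known reaction is the Danheiser benzannulation of siloxyalkynes with vinylketenes from unsaturated alpha-diazo ketones. Ring A is the only ring closed, by 6-pi electrocyclisation of the ketene carbon onto the pyranone alpha carbon (the future C4a), and tautomerisation is driven by aromatisation and by the hydrogen bond from the new C5 hydroxyl to the C4 carbonyl. No stereocentre is formed; the flavanone C2 and the cyclohexene triad are spectators, C3 being neither alpha to a carbonyl nor a reacting atom. The selectivity needed is the regiochemistry of the [2+2] step, which the polarisation of the siloxyalkyne secures: its nucleophilic carbon, the one bonded to C3, attacks the ketene carbonyl carbon, so C3 ends up between the free C5 hydroxyl and the C7 silyl ether. Closure can occur at only one vinyl terminus, so 6- versus 8-substitution does not arise. Long-wavelength light is chosen because the aryl ethers and the masked C4 carbinol do not absorb there.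

Step 21
Reactants: 35 key-step product (5-OH, 7-OTIPS, C4 triethylsilyloxy carbinol)
Product: 36 the corresponding free carbinol (5-OH, 7-OTIPS)
Conditions: HF·pyridine, pyridine, THF, 0 °C
Reagents that add atoms: none
Why: Buffered HF removes the alkyl triethylsilyl ether much faster than the aryl triisopropylsilyl ether or the acetals.

Step 22
Reactants: 36 free carbinol (5-OH, 7-OTIPS)
Product: 37 C4 aryl ketone (5-OH, 7-OTIPS, five MOM ethers)
Conditions: DMP, pyridine, CH2Cl2, 0 °C to rt
Reagents that add atoms: none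
Why: Periodinane oxidation of the benzylic alcohol; the only free phenol is the chelated, doubly ortho-substituted C5 hydroxyl, and C4 now sits alpha to the ketone in its stable all-trans arrangement.

Step 23
Reactants: 37 C4 aryl ketone (5-OH, 7-OTIPS, five MOM ethers)
Product: 38 5,7-dihydroxy pentakis(methoxymethyl) ether
Conditions: Bu4NF, AcOH, THF, 0 °C
Reagents that add atoms: none
Why: Fluoride cleaves the aryl silyl ether; acetic acid keeps the medium from becoming basic enough to open the flavanone.

Step 24
Reactants: 38 5,7-dihydroxy pentakis(methoxymethyl) ether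
Product: 39 target CNP0235243.2
Conditions: HCl (3 M aq), MeOH, rt to 40 °C
Reagents that add atoms: none
Why: Acid-catalysed acetal exchange with methanol frees the five phenols; mild temperature limits prenyl cyclisation and C2 epimerisation.

## Compound list

1 | 2,4-dihydroxybenzaldehyde | O=Cc1ccc(O)cc1O | starting material
2 | 2,4-bis(methoxymethoxy)benzaldehyde | O=Cc1ccc(OCOC)cc1OCOC | intermediate
3 | (E)-3-[2,4-bis(methoxymethoxy)phenyl]prop-2-enal | O=C/C=C/c1ccc(OCOC)cc1OCOC | intermediate
4 | (E)-4-methoxybut-3-en-2-one | CO/C=C/C(C)=O | starting material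
5 | trans-2,5-diphenylpyrrolidine (one enantiomer; configuration of the pyrrolidine not encoded in the SMILES of 5–8 and 13) | N1C(c2ccccc2)CCC1c1ccccc1 | starting material
6 | (E)-4-(trans-2,5-diphenylpyrrolidin-1-yl)but-3-en-2-one | CC(=O)/C=C/N1C(c2ccccc2)CCC1c1ccccc1 | intermediate
7 | trans-1-[(1E)-3-(tert-butyldimethylsilyloxy)buta-1,3-dien-1-yl]-2,5-diphenylpyrrolidine | C=C(O[Si](C)(C)C(C)(C)C)/C=C/N1C(c2ccccc2)CCC1c1ccccc1 | intermediate
8 | (1R,2S,6S)-6-Ar1-4-(tert-butyldimethylsilyloxy)-2-(trans-2,5-diphenylpyrrolidin-1-yl)cyclohex-3-ene-1-carbaldehyde | CC(C)(C)[Si](C)(C)OC1=C[C@H](N2C(c3ccccc3)CCC2c2ccccc2)[C@H](C=O)[C@@H](c2ccc(OCOC)cc2OCOC)C1 | intermediate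
9 | 4-bromophenol | Oc1ccc(Br)cc1 | starting material
10 | 4-bromo-2-(3-methylbut-2-en-1-yl)phenol | CC(C)=CCc1cc(Br)ccc1O | intermediate
11 | 4-bromo-1-(methoxymethoxy)-2-(3-methylbut-2-en-1-yl)benzene | COCOc1ccc(Br)cc1CC=C(C)C | intermediate
12 | [4-(methoxymethoxy)-3-(3-methylbut-2-en-1-yl)phenyl]lithium | [Li]c1ccc(OCOC)c(CC=C(C)C)c1 | intermediate
13 | carbinol from 8 and 12 (ring configuration as in 8; carbinol epimers) | CC(C)(C)[Si](C)(C)OC1=C[C@H](N2C(c3ccccc3)CCC2c2ccccc2)[C@H](C(O)c2ccc(OCOC)c(CC=C(C)C)c2)[C@@H](c2ccc(OCOC)cc2OCOC)C1 | intermediate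
14 | (4S,5S)-5-Ar1-4-[Ar2(hydroxy)methyl]cyclohex-2-en-1-one (4,5-trans; carbinol epimers) | O=C1C=C[C@H](C(O)c2ccc(OCOC)c(CC=C(C)C)c2)[C@@H](c2ccc(OCOC)cc2OCOC)C1 | intermediate
15 | (4S,5S)-5-Ar1-4-[Ar2(triethylsilyloxy)methyl]cyclohex-2-en-1-one | O=C1C=C[C@H](C(O[Si](CC)(CC)CC)c2ccc(OCOC)c(CC=C(C)C)c2)[C@@H](c2ccc(OCOC)cc2OCOC)C1 | intermediate
16 | (1R,4S,5S)-5-Ar1-1-(4-methylpent-3-en-1-yl)-4-[Ar2(triethylsilyloxy)methyl]cyclohex-2-en-1-ol (hydroxyl cis to the C5 aryl) | O[C@@]1(CCC=C(C)C)C=C[C@H](C(O[Si](CC)(CC)CC)c2ccc(OCOC)c(CC=C(C)C)c2)[C@@H](c2ccc(OCOC)cc2OCOC)C1 | intermediate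
17 | tributylstannylmethyl ether of 16 | CCCC[Sn](CCCC)(CCCC)CO[C@@]1(CCC=C(C)C)C=C[C@H](C(O[Si](CC)(CC)CC)c2ccc(OCOC)c(CC=C(C)C)c2)[C@@H](c2ccc(OCOC)cc2OCOC)C1 | intermediate
18 | lithiomethyl ether of 16 | [Li]CO[C@@]1(CCC=C(C)C)C=C[C@H](C(O[Si](CC)(CC)CC)c2ccc(OCOC)c(CC=C(C)C)c2)[C@@H](c2ccc(OCOC)cc2OCOC)C1 | intermediate
19 | (3R,4R,5S)-5-Ar1-3-(hydroxymethyl)-1-(4-methylpent-3-en-1-yl)-4-[Ar2(triethylsilyloxy)methyl]cyclohex-1-ene (all-trans) | CC(C)=CCCC1=C[C@@H](CO)[C@H](C(O[Si](CC)(CC)CC)c2ccc(OCOC)c(CC=C(C)C)c2)[C@@H](c2ccc(OCOC)cc2OCOC)C1 | intermediate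
20 | (3R,4R,5S)-3-formyl analogue of 19 | CC(C)=CCCC1=C[C@@H](C=O)[C@H](C(O[Si](CC)(CC)CC)c2ccc(OCOC)c(CC=C(C)C)c2)[C@@H](c2ccc(OCOC)cc2OCOC)C1 | intermediate
21 | (3R,4S,5S)-3-(2,2-dibromoethenyl) analogue of 19 | CC(C)=CCCC1=C[C@@H](C=C(Br)Br)[C@H](C(O[Si](CC)(CC)CC)c2ccc(OCOC)c(CC=C(C)C)c2)[C@@H](c2ccc(OCOC)cc2OCOC)C1 | intermediate
22 | lithium acetylide at C3 (configuration as in 21) | CC(C)=CCCC1=C[C@@H](C#C[Li])[C@H](C(O[Si](CC)(CC)CC)c2ccc(OCOC)c(CC=C(C)C)c2)[C@@H](c2ccc(OCOC)cc2OCOC)C1 | intermediate
23 | lithium ynolate at C3 (configuration as in 21) | CC(C)=CCCC1=C[C@@H](C#CO[Li])[C@H](C(O[Si](CC)(CC)CC)c2ccc(OCOC)c(CC=C(C)C)c2)[C@@H](c2ccc(OCOC)cc2OCOC)C1 | intermediate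
24 | (3R,4R,5S)-5-Ar1-1-(4-methylpent-3-en-1-yl)-4-[Ar2(triethylsilyloxy)methyl]-3-[(triisopropylsilyloxy)ethynyl]cyclohex-1-ene | CC(C)=CCCC1=C[C@@H](C#CO[Si](C(C)C)(C(C)C)C(C)C)[C@H](C(O[Si](CC)(CC)CC)c2ccc(OCOC)c(CC=C(C)C)c2)[C@@H](c2ccc(OCOC)cc2OCOC)C1 | intermediate
25 | ethyl 2,4-dioxopentanoate | CCOC(=O)C(=O)CC(C)=O | starting material
26 | ethyl (2Z)-2,4-bis(trimethylsilyloxy)penta-2,4-dienoate | CCOC(=O)/C(O[Si](C)(C)C)=C/C(=C)O[Si](C)(C)C | intermediate
27 | ethyl (6S)-6-Ar1-6-hydroxy-2,4-dioxohexanoate | CCOC(=O)C(=O)CC(=O)C[C@H](O)c1ccc(OCOC)cc1OCOC | intermediate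
28 | ethyl (2S)-2-Ar1-4-oxo-3,4-dihydro-2H-pyran-6-carboxylate | CCOC(=O)C1=CC(=O)C[C@@H](c2ccc(OCOC)cc2OCOC)O1 | intermediate
29 | (2S)-2-Ar1-4-oxo-3,4-dihydro-2H-pyran-6-carboxylic acid | OC(=O)C1=CC(=O)C[C@@H](c2ccc(OCOC)cc2OCOC)O1 | intermediate
30 | (2S)-2-Ar1-4-oxo-3,4-dihydro-2H-pyran-6-carbonyl chloride | ClC(=O)C1=CC(=O)C[C@@H](c2ccc(OCOC)cc2OCOC)O1 | intermediate
31 | (2S)-2-Ar1-6-(diazoacetyl)-2,3-dihydro-4H-pyran-4-one | [N-]=[N+]=CC(=O)C1=CC(=O)C[C@@H](c2ccc(OCOC)cc2OCOC)O1 | intermediate
32 | (2S)-2-Ar1-6-(2-oxoethenyl)-2,3-dihydro-4H-pyran-4-one (vinylketene) | O=C=CC1=CC(=O)C[C@@H](c2ccc(OCOC)cc2OCOC)O1 | intermediate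
33 | 4-(pyranonyl)-3-(triisopropylsilyloxy)cyclobut-2-enone bonded at C2 to C3 of the cyclohexene of 24 | CC(C)=CCCC1=C[C@@H](C2=C(O[Si](C(C)C)(C(C)C)C(C)C)C(C3=CC(=O)C[C@@H](c4ccc(OCOC)cc4OCOC)O3)C2=O)[C@H](C(O[Si](CC)(CC)CC)c2ccc(OCOC)c(CC=C(C)C)c2)[C@@H](c2ccc(OCOC)cc2OCOC)C1 | intermediate
34 | dienylketene from ring opening of 33 | CC(C)=CCCC1=C[C@@H](C(=C=O)C(O[Si](C(C)C)(C(C)C)C(C)C)=CC2=CC(=O)C[C@@H](c3ccc(OCOC)cc3OCOC)O2)[C@H](C(O[Si](CC)(CC)CC)c2ccc(OCOC)c(CC=C(C)C)c2)[C@@H](c2ccc(OCOC)cc2OCOC)C1 | intermediate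
35 | (2S)-2-Ar1-5-hydroxy-7-(triisopropylsilyloxy)chroman-4-one bonded at C6 to C3 of the (3R,4R,5S)-cyclohexene carrying C1 4-methylpent-3-enyl, C4 Ar2(triethylsilyloxy)methyl and C5 Ar1 | CC(C)=CCCC1=C[C@@H](c2c(O[Si](C(C)C)(C(C)C)C(C)C)cc3c(c2O)C(=O)C[C@@H](c2ccc(OCOC)cc2OCOC)O3)[C@H](C(O[Si](CC)(CC)CC)c2ccc(OCOC)c(CC=C(C)C)c2)[C@@H](c2ccc(OCOC)cc2OCOC)C1 | intermediate
36 | as 35 with the free C4 carbinol Ar2(hydroxy)methyl | CC(C)=CCCC1=C[C@@H](c2c(O[Si](C(C)C)(C(C)C)C(C)C)cc3c(c2O)C(=O)C[C@@H](c2ccc(OCOC)cc2OCOC)O3)[C@H](C(O)c2ccc(OCOC)c(CC=C(C)C)c2)[C@@H](c2ccc(OCOC)cc2OCOC)C1 | intermediate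
37 | as 36 with the C4 ketone (Ar2-carbonyl); 5-OH, 7-OTIPS, five MOM ethers | CC(C)=CCCC1=C[C@@H](c2c(O[Si](C(C)C)(C(C)C)C(C)C)cc3c(c2O)C(=O)C[C@@H](c2ccc(OCOC)cc2OCOC)O3)[C@H](C(=O)c2ccc(OCOC)c(CC=C(C)C)c2)[C@@H](c2ccc(OCOC)cc2OCOC)C1 | intermediate
38 | as 37 with free 5- and 7-hydroxyls; five MOM ethers | CC(C)=CCCC1=C[C@@H](c2c(O)cc3c(c2O)C(=O)C[C@@H](c2ccc(OCOC)cc2OCOC)O3)[C@H](C(=O)c2ccc(OCOC)c(CC=C(C)C)c2)[C@@H](c2ccc(OCOC)cc2OCOC)C1 | intermediate
39 | CNP0235243.2: (2S)-2-(2,4-dihydroxyphenyl)-5,7-dihydroxychroman-4-one bonded at C6 to C3 of the (3R,4R,5S)-cyclohex-1-ene carrying C1 4-methylpent-3-enyl, C4 4-hydroxy-3-(3-methylbut-2-enyl)benzoyl and C5 2,4-dihydroxyphenyl | CC(C)=CCCC1=C[C@@H](c2c(O)cc3c(c2O)C(=O)C[C@@H](c2ccc(O)cc2O)O3)[C@H](C(=O)c2ccc(O)c(CC=C(C)C)c2)[C@@H](c2ccc(O)cc2O)C1 | target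

## Step count and risks

Total step count: 24. Longest linear sequence: 16 steps (1 → 2 → 3 → 8 → 14 → 15 → 16 → 17 → 19 → 20 → 21 → 24 → 35 → 36 → 37 → 38 → 39).

**Step 20 (key step).** The branched C3 substituent may slow the [2+2] cycloaddition enough for ketene dimerisation to compete, and the flavanone product may itself undergo photochemical ring opening on prolonged irradiation. The fallback generates the same vinylketene without light. Diazo ketone 31 is rearranged with silver benzoate and Et3N in aqueous THF (Arndt–Eistert homologation) to [(2S)-2-Ar1-4-oxo-3,4-dihydro-2H-pyran-6-yl]acetic acid F1. This is converted with 1-chloro-N,N,2-trimethylprop-1-en-1-amine into the acid chloride F2. Slow addition of iPr2NEt to F2 and 24 in toluene at 25 to 80 °C dehydrochlorinates F2 to 32, which goes on through 33 and 34 and rejoins the route at 35.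

**Step 17.** The ester-bearing dienol ether is less nucleophilic than the usual dienes, so turnover or face selectivity of the titanium-catalysed aldol may be poor, and the acid closure may cost an acetal. The fallback builds the same carbon chain stepwise from 2. Titanium–BINOL-catalysed allylation with allyltributylstannane gives (S)-1-Ar1-but-3-en-1-ol F3; TBSCl and imidazole give its silyl ether F4; Wacker oxidation (PdCl2, CuCl, O2, DMF–H2O) gives the methyl ketone F5; Claisen condensation with diethyl oxalate (LiN(SiMe3)2, −78 °C) gives the silyloxy diketo ester F6. Desilylation with HF·pyridine followed by catalytic CSA gives 27 and then 28, where the route resumes.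

**Step 19.** Diazomethane may add as a dipole to the electron-poor ring alkene instead of being acylated. The fallback avoids diazomethane. Acid chloride 30 is coupled with methylzinc chloride under Pd(PPh3)4 (Negishi acylation) to give the 6-acetyl dihydropyranone F7. This is trifluoroacetylated at the methyl group (LiN(SiMe3)2, CF3CO2CH2CF3, −78 °C) to the diketone F8, and detrifluoroacetylative diazo transfer (MsN3, Et3N, H2O, MeCN) gives 31.

**Step 12 (with step 11).** O-Alkylation of the hindered tertiary alkoxide may be incomplete. The rearrangement requires the C1 oxygen to be pseudoaxial, which forces the C5 aryl group axial as well, so a [1,2]-shift or simple protonation may compete with the [2,3] pathway. The fallback uses a [3,3] shift with the same suprafacial outcome and reaches the ynolate without an aldehyde. Alcohol 16 is acetylated (Ac2O, DMAP) to acetate F9. Ireland–Claisen rearrangement (LDA, TMSCl, THF, −78 °C to rt) gives the C3 acetic acid F10. TMSCHN2 gives methyl ester F11, and double alpha-bromination (LiN(SiMe3)2, CBr4, twice) gives the dibromo ester F12. Treatment with t-BuLi at −78 to 0 °C cleaves F12 to ynolate 23, which is silylated with TIPSOTf to rejoin the route at 24.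

**Step 24.** Protic acid may close the prenyl group onto the liberated ortho phenol, epimerise the flavanone C2 through ring opening, or leave acetals behind if kept mild enough to avoid both. The fallback replaces protonation by aprotic thiol-assisted acetal transfer (ZnBr2, n-PrSH, CH2Cl2, 0 °C), applied to 38 and giving 39 directly.

## Further compounds

F1 | step 20 | [(2S)-2-Ar1-4-oxo-3,4-dihydro-2H-pyran-6-yl]acetic acid | OC(=O)CC1=CC(=O)C[C@@H](c2ccc(OCOC)cc2OCOC)O1
F2 | step 20 | [(2S)-2-Ar1-4-oxo-3,4-dihydro-2H-pyran-6-yl]acetyl chloride | ClC(=O)CC1=CC(=O)C[C@@H](c2ccc(OCOC)cc2OCOC)O1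
F3 | step 17 | (S)-1-[2,4-bis(methoxymethoxy)phenyl]but-3-en-1-ol | C=CC[C@H](O)c1ccc(OCOC)cc1OCOC
F4 | step 17 | tert-butyldimethylsilyl ether of F3 | C=CC[C@H](O[Si](C)(C)C(C)(C)C)c1ccc(OCOC)cc1OCOC
F5 | step 17 | (S)-4-[2,4-bis(methoxymethoxy)phenyl]-4-(tert-butyldimethylsilyloxy)butan-2-one | CC(=O)C[C@H](O[Si](C)(C)C(C)(C)C)c1ccc(OCOC)cc1OCOC
F6 | step 17 | ethyl (6S)-6-Ar1-6-(tert-butyldimethylsilyloxy)-2,4-dioxohexanoate | CCOC(=O)C(=O)CC(=O)C[C@H](O[Si](C)(C)C(C)(C)C)c1ccc(OCOC)cc1OCOC
F7 | step 19 | (2S)-6-acetyl-2-Ar1-2,3-dihydro-4H-pyran-4-one | CC(=O)C1=CC(=O)C[C@@H](c2ccc(OCOC)cc2OCOC)O1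
F8 | step 19 | (2S)-2-Ar1-6-(4,4,4-trifluoro-3-oxobutanoyl)-2,3-dihydro-4H-pyran-4-one | O=C(CC(=O)C(F)(F)F)C1=CC(=O)C[C@@H](c2ccc(OCOC)cc2OCOC)O1
F9 | step 12 | acetate of 16 | CC(=O)O[C@@]1(CCC=C(C)C)C=C[C@H](C(O[Si](CC)(CC)CC)c2ccc(OCOC)c(CC=C(C)C)c2)[C@@H](c2ccc(OCOC)cc2OCOC)C1
F10 | step 12 | C3 acetic acid (all-trans cyclohexene as in 19) | CC(C)=CCCC1=C[C@@H](CC(=O)O)[C@H](C(O[Si](CC)(CC)CC)c2ccc(OCOC)c(CC=C(C)C)c2)[C@@H](c2ccc(OCOC)cc2OCOC)C1
F11 | step 12 | methyl ester of F10 | CC(C)=CCCC1=C[C@@H](CC(=O)OC)[C@H](C(O[Si](CC)(CC)CC)c2ccc(OCOC)c(CC=C(C)C)c2)[C@@H](c2ccc(OCOC)cc2OCOC)C1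
F12 | step 12 | alpha,alpha-dibromo ester of F11 | CC(C)=CCCC1=C[C@@H](C(Br)(Br)C(=O)OC)[C@H](C(O[Si](CC)(CC)CC)c2ccc(OCOC)c(CC=C(C)C)c2)[C@@H](c2ccc(OCOC)cc2OCOC)C1
F0 | step 24 | none | none
A1 | alternative 1 | 4-Ar1-6-(4-methylpent-3-enyl)-6-[(E)-2-(2,4,6-tris(methoxymethoxy)phenyl)ethenyl]tetrahydropyran-2-one | O=C1C[C@@H](c2ccc(OCOC)cc2OCOC)C[C@](CCC=C(C)C)(/C=C/c2c(OCOC)cc(OCOC)cc2OCOC)O1
A2 | alternative 1 | 3,4,5-all-cis cyclohexene-4-carboxylic acid | CC(C)=CCCC1=C[C@@H](c2c(OCOC)cc(OCOC)cc2OCOC)[C@@H](C(=O)O)[C@@H](c2ccc(OCOC)cc2OCOC)C1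
A3 | alternative 2 | 6-methyl-2-(trimethylsilyloxy)hepta-1,5-diene | C=C(CCC=C(C)C)O[Si](C)(C)C
A4 | alternative 2 | methyl 2-[2,4-bis(methoxymethoxy)benzylidene]-4-(dimethoxyphosphoryl)-3-oxobutanoate | COC(=O)C(=Cc1ccc(OCOC)cc1OCOC)C(=O)CP(=O)(OC)OC
A5 | alternative 2 | methyl trans-6-Ar1-4-(4-methylpent-3-enyl)-2-oxocyclohex-3-ene-1-carboxylate | CC(C)=CCCC1=CC(=O)[C@H](C(=O)OC)[C@@H](c2ccc(OCOC)cc2OCOC)C1
A6 | alternative 3 | open-chain ortho-hydroxybenzylic alcohol with the aryl ketone and the C3 aryl centre | CC(C)=CCC/C(CC(O)c1ccc(OCOC)cc1O)=C/[C@H](CC(=O)c1ccc(OCOC)c(CC=C(C)C)c1)c1c(OCOC)cc(OCOC)cc1OCOC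
A7 | alternative 3 | all-trans cyclohexene with the free ortho phenol on the C5 aryl | CC(C)=CCCC1=C[C@@H](c2c(OCOC)cc(OCOC)cc2OCOC)[C@H](C(=O)c2ccc(OCOC)c(CC=C(C)C)c2)[C@@H](c2ccc(OCOC)cc2O)C1
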